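Ring atoms are numbered C1 (OMe), C2=C3 (C3 bears C7H2OBz), C4 (OH), C5 (OBz), C6 (OH). The plan cuts C3–C4, because C4 is a free secondary allylic carbinol attached to the substituted alkene carbon C3 of the cyclohexene. One CrCl2/NiCl2-mediated alkenyl iodide–aldehyde coupling makes that bond, closes the six-membered ring and creates C4. The open-chain precursor is carved from D-glucuronolactone acetonide, which supplies C5, C6 and C1 with every oxygen distinguished. It carries the (Z)-C2=C3 iodide, the final O5 benzoate, a formate on O6 and a silyl ether on O7. After ring closure only one deprotection and the benzoylation of primary O7 remain.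

Key step: step 9

Assumption: the hemiacetal carbons of 4 and 14 are anomeric mixtures and are written without configuration, because both centres vanish in the next step. The carbons of 1 are called G1–G6. G2, G3, G4, G5 and G6 become ring C4, C5, C6, C1 and C2, and G1 ends as the formyl carbon on O6.

Step 1
Reactants: 1 1,2-O-isopropylidene-α-D-glucofuranurono-6,3-lactone; 2 iodomethane
Product: 3 1,2-O-isopropylidene-5-O-methyl-α-D-glucofuranurono-6,3-lactone
Conditions: MeI (excess), Ag2O, 4 Å MS, MeCN, rt, dark
Reagents that add atoms: iodomethane, CI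
Why: Purdie methylation, a Williamson-type O-alkylation promoted by Ag2O, etherifies the only free hydroxyl (G5-OH, the future C1-OMe) without any strong base, so the lactone stays closed and the adjacent stereocentre is retained.

Step 2
Reactants: 3 1,2-O-isopropylidene-5-O-methyl-α-D-glucofuranurono-6,3-lactone
Product: 4 1,2-O-isopropylidene-5-O-methyl-α-D-gluco-hexodialdo-1,4:6,3-difuranose (6,3-lactol)
Conditions: i-Bu2AlH (1.2 equiv), CH2Cl2, −78 °C; aq. potassium sodium tartrate
Reagents that add atoms: none
Why: Partial reduction of a γ-lactone with i-Bu2AlH stops at the tetrahedral aluminate at −78 °C and releases the bicyclic lactol on work-up, with the acetonide and all sugar stereocentres untouched.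

Step 3
Reactants: 4 the 6,3-lactol; 5 ethyl (triphenyl-λ5-phosphanylidene)acetate; 6 N-iodosuccinimide
Product: 8 ethyl (6Z)-6,7-dideoxy-7-iodo-1,2-O-isopropylidene-5-O-methyl-α-D-gluco-oct-6-enofuranuronate, via iodo ylide 7 (not isolated)
Conditions: 5, NIS, CH2Cl2, −20 °C; then 4, PhCO2H (cat.), rt → 40 °C
Reagents that add atoms: ethyl (triphenyl-λ5-phosphanylidene)acetate, CCOC(=O)C=P(c1ccccc1)(c1ccccc1)c1ccccc1; N-iodosuccinimide, O=C1CCC(=O)N1I
Why: Wittig olefination of a lactol through its open hydroxy aldehyde with the stabilised α-iodo ylide 7, made beforehand in the same flask by iodination of 5, should place the ester trans to the sugar chain and hence iodine cis to C1 (Z), while it frees G3-OH, the future O5, as the only hydroxyl.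

Step 4
Reactants: 8 the (Z)-iodoenoate
Product: 9 (6Z)-6,7-dideoxy-7-iodo-1,2-O-isopropylidene-5-O-methyl-α-D-gluco-oct-6-enofuranose (3-OH and 8-OH free)
Conditions: i-Bu2AlH (3.5 equiv), CH2Cl2, −78 °C; aq. potassium sodium tartrate
Reagents that add atoms: none
Why: 1,2-Reduction of an α,β-unsaturated ester by i-Bu2AlH gives the allylic alcohol without touching the C–I bond or the alkene geometry at −78 °C, and it removes the Michael acceptor to which G3-OH could add.

Step 5
Reactants: 9 the iodoalkenyl diol; 10 tert-butyl(chloro)diphenylsilane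
Product: 11 (6Z)-8-O-(tert-butyldiphenylsilyl)-6,7-dideoxy-7-iodo-1,2-O-isopropylidene-5-O-methyl-α-D-gluco-oct-6-enofuranose
Conditions: TBDPSCl (1.05 equiv), imidazole, CH2Cl2, 0 °C
Reagents that add atoms: tert-butyl(chloro)diphenylsilane, CC(C)(C)[Si](Cl)(c1ccccc1)c1ccccc1
Why: Chemoselective silylation with the bulky chlorosilane takes the primary allylic hydroxyl O7 and leaves the hindered secondary G3-OH, and this silyl ether is chosen because it survives the aqueous acid of step 7 and is no leaving group β to the later alkenylmetal.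

Step 6
Reactants: 11 the O7 silyl ether; 12 benzoyl chloride
Product: 13 (6Z)-3-O-benzoyl-8-O-(tert-butyldiphenylsilyl)-6,7-dideoxy-7-iodo-1,2-O-isopropylidene-5-O-methyl-α-D-gluco-oct-6-enofuranose
Conditions: BzCl, pyridine, DMAP (cat.), CH2Cl2, 0 °C → rt
Reagents that add atoms: benzoyl chloride, O=C(Cl)c1ccccc1
Why: DMAP-catalysed acylation of the single remaining hydroxyl installs the O5 benzoate of the target unambiguously, so no regioselective acylation of a polyol is ever needed.

Step 7
Reactants: 13 the 3-O-benzoate
Product: 14 (6Z)-3-O-benzoyl-8-O-(tert-butyldiphenylsilyl)-6,7-dideoxy-7-iodo-5-O-methyl-D-gluco-oct-6-enofuranose (1-OH and 2-OH free)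
Conditions: TFA–H2O (4:1), CH2Cl2, 0 °C
Reagents that add atoms: none
Why: Acid-catalysed acetal hydrolysis frees the G1/G2 diol, while the benzoate, silyl ether, methyl ether and alkenyl iodide tolerate brief cold aqueous TFA, the G5 methyl ether locks the furanose form and the trans O2/O3 relation blocks acyl migration.

Step 8
Reactants: 14 the furanose 1,2-diol
Product: 15 (2S,3R,4R,5Z)-2-O-benzoyl-7-O-(tert-butyldiphenylsilyl)-5,6-dideoxy-3-O-formyl-6-iodo-4-O-methyl-aldehydo-D-arabino-hept-5-enose (ring numbering: C4 aldehyde, O5 benzoate, O6 formate, C1-OMe, (Z)-C2=C3 iodide, O7 silyl ether)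
Conditions: NaIO4 on silica gel, CH2Cl2, rt; filtered and used at once
Reagents that add atoms: none
Why: Malaprade glycol cleavage of the hemiacetal 1,2-diol cuts G1–G2, so that G2 becomes the C4 aldehyde and G1 stays on the former ring oxygen as a formate that protects O6 at no extra cost, no stereocentre being involved and the neutral medium avoiding β-elimination.

Step 9
Reactants: 15 the (Z)-iodoalkenyl aldehyde
Product: 17 (1R,4R,5R,6R)-5-benzoyloxy-3-[(tert-butyldiphenylsilyloxy)methyl]-6-formyloxy-4-hydroxy-1-methoxycyclohex-2-ene, via alkenylchromium dichloride 16 (not isolated)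
Conditions: CrCl2 (8 equiv), NiCl2 (0.1 equiv), degassed DMF, slow addition of 15 to 0.005 M, rt; aq. NH4Cl
Reagents that add atoms: none
Why: CrCl2 reduces NiCl2 to zerovalent nickel, which enters the C3–I bond with retention of the alkene geometry and passes the alkenyl group on to trivalent chromium, and the alkenylchromium 16 then attacks the C4 aldehyde; this is the intramolecular Nozaki–Hiyama–Kishi reaction, the established way to close iodoalkenyl aldehydes to cyclic allylic alcohols. The cyclohexene closes in the 6-exo-trig mode (the C=O bond stays outside the new ring, C2=C3 lies inside it), which the Z-iodide allows because it holds C1 and the metal on the same side of the alkene. C4 should be formed as R, with its oxygen cis to O5, through polar Felkin–Anh attack anti to the C5–O bond, a bond made a better acceptor and a poorer chelating site by the benzoate. In the half-chair with O5 and O6 equatorial this mode puts the chromium alkoxide pseudoaxial, where it also avoids allylic 1,2-strain with C7. The step needs chemoselectivity for the aldehyde over the formate and the benzoate, secured by the low nucleophilicity of alkenylchromium reagents, freedom from β-elimination, secured by the silyl ether on O7, and ring closure over oligomerisation, secured by high dilution. The tightly bound chromium alkoxide is a weak nucleophile, so the O5 benzoate should not move to O4 before the mildly acidic quench.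

Step 10
Reactants: 17 the cyclised C4 carbinol
Product: 18 (1R,4R,5R,6R)-5-benzoyloxy-3-(hydroxymethyl)-1-methoxycyclohex-2-ene-4,6-diol
Conditions: AcCl (0.3 equiv), dry MeOH, 0 °C → rt
Reagents that add atoms: none
Why: Acid-catalysed methanolysis with HCl generated from AcCl transesterifies the formate quickly and cleaves the primary silyl ether more slowly, whereas the benzoate is far less reactive and the acidic medium suppresses the base-induced acyl shift from O5 to O4 or O6.

Step 11
Reactants: 18 the O5-benzoyl triol; 12 benzoyl chloride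
Product: 19 target, (1R,4R,5R,6R)-5-benzoyloxy-3-(benzoyloxymethyl)-1-methoxycyclohex-2-ene-4,6-diol
Conditions: BzCl (1.05 equiv), 2,4,6-collidine, CH2Cl2, −40 → −10 °C
Reagents that add atoms: benzoyl chloride, O=C(Cl)c1ccccc1
Why: Chemoselective acylation at low temperature with one equivalent of BzCl and a hindered pyridine base takes the unhindered primary allylic O7-H in preference to the secondary O4-H and O6-H, which gives the target with all four stereocentres unchanged.

Compound list
1 | 1,2-O-isopropylidene-α-D-glucofuranurono-6,3-lactone | CC1(C)O[C@H]2O[C@@H]3[C@H](O)C(=O)O[C@@H]3[C@H]2O1 | starting material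
2 | iodomethane | CI | starting material
3 | 1,2-O-isopropylidene-5-O-methyl-α-D-glucofuranurono-6,3-lactone | CC1(C)O[C@H]2O[C@@H]3[C@H](OC)C(=O)O[C@@H]3[C@H]2O1 | intermediate
4 | 1,2-O-isopropylidene-5-O-methyl-α-D-gluco-hexodialdo-1,4:6,3-difuranose (lactol, mixture at G6) | CC1(C)O[C@H]2O[C@@H]3[C@H](OC)C(O)O[C@@H]3[C@H]2O1 | intermediate
5 | ethyl (triphenyl-λ5-phosphanylidene)acetate | CCOC(=O)C=P(c1ccccc1)(c1ccccc1)c1ccccc1 | starting material
6 | N-iodosuccinimide | O=C1CCC(=O)N1I | starting material
7 | ethyl iodo(triphenyl-λ5-phosphanylidene)acetate (not isolated) | CCOC(=O)C(I)=P(c1ccccc1)(c1ccccc1)c1ccccc1 | intermediate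
8 | ethyl (6Z)-6,7-dideoxy-7-iodo-1,2-O-isopropylidene-5-O-methyl-α-D-gluco-oct-6-enofuranuronate | CO[C@H](/C=C(\I)C(=O)OCC)[C@H]1O[C@@H]2OC(C)(C)O[C@@H]2[C@H]1O | intermediate
9 | (6Z)-6,7-dideoxy-7-iodo-1,2-O-isopropylidene-5-O-methyl-α-D-gluco-oct-6-enofuranose | CO[C@H](/C=C(\I)CO)[C@H]1O[C@@H]2OC(C)(C)O[C@@H]2[C@H]1O | intermediate
10 | tert-butyl(chloro)diphenylsilane | CC(C)(C)[Si](Cl)(c1ccccc1)c1ccccc1 | starting material
11 | 8-O-TBDPS ether of 9 | CO[C@H](/C=C(\I)CO[Si](c1ccccc1)(c1ccccc1)C(C)(C)C)[C@H]1O[C@@H]2OC(C)(C)O[C@@H]2[C@H]1O | intermediate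
12 | benzoyl chloride | O=C(Cl)c1ccccc1 | starting material
13 | 3-O-benzoate of 11 | CO[C@H](/C=C(\I)CO[Si](c1ccccc1)(c1ccccc1)C(C)(C)C)[C@H]1O[C@@H]2OC(C)(C)O[C@@H]2[C@H]1OC(=O)c1ccccc1 | intermediate
14 | furanose 1,2-diol from 13 (anomeric mixture) | CO[C@H](/C=C(\I)CO[Si](c1ccccc1)(c1ccccc1)C(C)(C)C)[C@H]1OC(O)[C@H](O)[C@H]1OC(=O)c1ccccc1 | intermediate
15 | (Z)-iodoalkenyl aldehyde, O5 benzoate, O6 formate, O7 TBDPS ether | CO[C@H](/C=C(\I)CO[Si](c1ccccc1)(c1ccccc1)C(C)(C)C)[C@@H](OC=O)[C@H](OC(=O)c1ccccc1)C=O | intermediate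
16 | alkenylchromium dichloride from 15 (not isolated, solvent ligands omitted) | CO[C@H](/C=C(\[Cr](Cl)Cl)CO[Si](c1ccccc1)(c1ccccc1)C(C)(C)C)[C@@H](OC=O)[C@H](OC(=O)c1ccccc1)C=O | intermediate
17 | cyclised C4 carbinol, O5 benzoate, O6 formate, O7 TBDPS ether | CO[C@@H]1C=C(CO[Si](c2ccccc2)(c2ccccc2)C(C)(C)C)[C@@H](O)[C@@H](OC(=O)c2ccccc2)[C@@H]1OC=O | intermediate
18 | O5-benzoyl triol | CO[C@@H]1C=C(CO)[C@@H](O)[C@@H](OC(=O)c2ccccc2)[C@@H]1O | intermediate
19 | CNP0349013.4 | CO[C@@H]1C=C(COC(=O)c2ccccc2)[C@@H](O)[C@@H](OC(=O)c2ccccc2)[C@@H]1O | target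

Total steps: 11. Longest linear sequence: 11 steps (1 → 19).

Steps most likely to fail

1. Step 9. The risk is poor facial selectivity at the aldehyde, should a chelated or pseudoequatorial transition state compete with the Felkin–Anh mode. The fallback sets out from 15. The coupling is run as before and the C4-epimeric carbinol F1 is separated. It is inverted by a Mitsunobu reaction with formic acid (PPh3, DIAD, THF, 0 °C), an SN2 displacement at the allylic carbon that should give the O4,O6-diformate F2. Methanolic HCl as in step 10 then strips both formates and the silyl ether, and the material rejoins the route at 18. The stereocentre is thus corrected by substitution and not set in the C–C bond formation.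

2. Step 3. The risks are slow opening of the lactol, erosion of the alkene geometry, and conjugate addition of the freed hydroxyl to the iodoenoate. The fallback sets out from 4.
 - Ohira–Bestmann homologation (dimethyl (1-diazo-2-oxopropyl)phosphonate, K2CO3, MeOH, rt) gives the terminal alkyne F3.
 - Double deprotonation (n-BuLi, THF, −78 °C) and paraformaldehyde give the propargylic alcohol F4.
 - Hydroxyl-directed trans-hydrostannation (Bu3SnH, [Cp*RuCl]4 cat., CH2Cl2, rt) places tin on the carbon next to CH2OH and hydrogen anti to it, which gives the (Z)-alkenylstannane F5.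
 - Iododestannylation with retention (I2, CH2Cl2, 0 °C) comes back to the route at 9 and bypasses 8.

3. Step 10. The risk is slow Si–O cleavage that forces long exposure to methanolic acid, with allylic solvolysis or loss or shift of the O5 benzoate. The fallback sets out from 17 and separates the two deprotections.
 - HF·pyridine (THF, 0 °C → rt) removes only silicon and gives the primary alcohol with the formate retained F6.
 - BzCl in pyridine/CH2Cl2 at −20 °C, with only the hindered O4-H as competitor, gives the O5,O7-dibenzoate O6-formate F7.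
 - A short treatment with catalytic HCl in MeOH at 0 °C cleaves the formate. The route is rejoined at 19 and 18 is bypassed.

Further compounds
F1 | step 9 | (1R,4S,5R,6R) C4 epimer of 17 | CO[C@@H]1C=C(CO[Si](c2ccccc2)(c2ccccc2)C(C)(C)C)[C@H](O)[C@@H](OC(=O)c2ccccc2)[C@@H]1OC=O
F2 | step 9 | (1R,4R,5R,6R) O4,O6-diformate, O5 benzoate, O7 TBDPS ether | CO[C@@H]1C=C(CO[Si](c2ccccc2)(c2ccccc2)C(C)(C)C)[C@@H](OC=O)[C@@H](OC(=O)c2ccccc2)[C@@H]1OC=O
F3 | step 3 | 6,7-dideoxy-1,2-O-isopropylidene-5-O-methyl-α-D-gluco-hept-6-ynofuranose | CO[C@H](C#C)[C@H]1O[C@@H]2OC(C)(C)O[C@@H]2[C@H]1O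
F4 | step 3 | 6,7-dideoxy-1,2-O-isopropylidene-5-O-methyl-α-D-gluco-oct-6-ynofuranose | CO[C@H](C#CCO)[C@H]1O[C@@H]2OC(C)(C)O[C@@H]2[C@H]1O
F5 | step 3 | (6Z)-6,7-dideoxy-1,2-O-isopropylidene-5-O-methyl-7-(tributylstannyl)-α-D-gluco-oct-6-enofuranose | CO[C@H](/C=C(\[Sn](CCCC)(CCCC)CCCC)CO)[C@H]1O[C@@H]2OC(C)(C)O[C@@H]2[C@H]1O
F6 | step 10 | (1R,4R,5R,6R)-5-benzoyloxy-6-formyloxy-3-(hydroxymethyl)-4-hydroxy-1-methoxycyclohex-2-ene | CO[C@@H]1C=C(CO)[C@@H](O)[C@@H](OC(=O)c2ccccc2)[C@@H]1OC=O
F7 | step 10 | O6-formate of the target | CO[C@@H]1C=C(COC(=O)c2ccccc2)[C@@H](O)[C@@H](OC(=O)c2ccccc2)[C@@H]1OC=O
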